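**Retrosynthetic overview**
1. Target ⇒ 6,8-dibromo-3-iodo-5,7-dimethoxyflavone. The 3-, 6- and 8-OMe groups are installed last, in one copper-mediated triple C–O coupling (key step B).
2. ⇒ 1-(3,5-dibromo-2,4,6-trimethoxyphenyl)-3-phenylpropynone. O1–C2 and C3–I are made together by ICl-induced demethylative 6-endo-dig iodocyclisation, with an aryl methyl ether as the nucleophile (key step A). This avoids the chalcone/Algar–Flynn–Oyamada and Baker–Venkataraman/Allan–Robinson routes and needs no free phenol.
3. ⇒ NBS dibromination of the symmetric 2,4,6-trimethoxyphenyl ynone. The bromines first block the ring against ICl and then serve as handles for methoxylation.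
4. ⇒ phenylacetylene + 2,4,6-trimethoxybenzaldehyde (acetylide addition, then MnO2).
5. Ring order: rings A and B are bought as benzene rings. The pyranone ring C is the only ring formed (step 4).

Assumption: the target has no stereocentre, stereogenic axis or stereogenic double bond, so it is achiral and "single enantiomer" requires nothing. The only stereocentre on the route (carbinol 5, racemic) is erased in step 2.

**Route**

Step 1
Reactants: 1 phenylacetylene; 2 2,4,6-trimethoxybenzaldehyde
Product: 5 rac-1-(2,4,6-trimethoxyphenyl)-3-phenylprop-2-yn-1-ol, via lithium phenylacetylide 3 (not isolated), via lithium propargylic alkoxide 4 (not isolated)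
Conditions: n-BuLi (1.05 equiv), THF, −78 °C; then 2, −78 → 0 °C; H2O quench; product used crude
Reagents that add atoms: none
Why: This is a 1,2-addition of a lithium acetylide to an aromatic aldehyde (carbonyl alkynylation), and the new carbinol centre is racemic and is erased in step 2, so no control is needed.

Step 2
Reactants: 5 rac-1-(2,4,6-trimethoxyphenyl)-3-phenylprop-2-yn-1-ol
Product: 6 1-(2,4,6-trimethoxyphenyl)-3-phenylprop-2-yn-1-one
Conditions: activated MnO2 (10 equiv), CH2Cl2, rt
Reagents that add atoms: none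
Why: MnO2 oxidises the doubly activated (benzylic and propargylic) alcohol under neutral conditions, so the acid-labile electron-rich carbinol does not ionise.

Step 3
Reactants: 6 1-(2,4,6-trimethoxyphenyl)-3-phenylprop-2-yn-1-one
Product: 8 1-(3,5-dibromo-2,4,6-trimethoxyphenyl)-3-phenylprop-2-yn-1-one, via 3-bromo ynone 7 (not isolated)
Conditions: NBS (2.1 equiv), MeCN, 0 °C → rt, dark
Reagents that add atoms: N-bromosuccinimide, O=C1CCC(=O)N1Br
Why: In this electrophilic aromatic substitution the two remaining ring C–H positions are equivalent and each is ortho/para to three methoxy groups, so only one dibromide can form, while the acyl-conjugated alkyne and the plain phenyl ring are too electron-poor for NBS.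

Step 4
Reactants: 8 1-(3,5-dibromo-2,4,6-trimethoxyphenyl)-3-phenylprop-2-yn-1-one
Product: 10 6,8-dibromo-3-iodo-5,7-dimethoxyflavone, via O-methyl oxonium chloride 9 (not isolated)
Conditions: ICl (1.5 equiv), CH2Cl2, −78 °C → rt; aq Na2S2O3
Reagents that add atoms: iodine monochloride, ClI
Why: In this Larock-type electrophilic iodocyclisation of a 2-methoxyaryl ynone, I+ activates the alkyne, an ortho-OMe oxygen attacks the phenyl-bearing carbon 6-endo-dig and chloride removes the oxonium methyl by SN2, and because both ortho-OMe groups are equivalent and the ring has no free C–H, one regioisomer forms without ring iodination.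

Step 5
Reactants: 10 6,8-dibromo-3-iodo-5,7-dimethoxyflavone
Product: 14 3,5,6,7,8-pentamethoxyflavone (target), via 6,8-dibromo-3,5,7-trimethoxyflavone 11 (not isolated), via 8-bromo-3,5,6,7-tetramethoxyflavone 12 (not isolated), via 6-bromo-3,5,7,8-tetramethoxyflavone 13 (not isolated)
Conditions: NaOMe (12 equiv, 25 wt% in MeOH), CuBr (0.5 equiv), DMF, 110 °C, Ar
Reagents that add atoms: sodium methoxide, [Na+].[O-]C
Why: Proposed new method: three Ullmann-type C(sp2)–O couplings are run in one pot, in which Cu(I)OMe formed in situ inserts into each C–X bond (oxidative addition to Cu(III), then C–O reductive elimination), first at the weak C3–I bond of the electron-poor α-iodoenone (giving 11) and then at the two aryl C–Br bonds, whose flanking ether oxygens pre-coordinate copper (12 or 13, then 14); methoxide addition at C2 is reversible and can only re-close to the same pyranone because the 5-oxygen is capped as a methyl ether; the closest known reaction types are the CuBr/NaOMe methanolysis of 6,8-dibromoflavones and polybromoanisoles and the copper-catalysed alkoxylation of vinyl iodides, and what is new is the use of a 3-iodoflavone C–I bond and running all three couplings at once; no stereocentre is formed.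

**Compound list**
1 | phenylacetylene | C#Cc1ccccc1 | starting material
2 | 2,4,6-trimethoxybenzaldehyde | COc1cc(OC)c(C=O)c(OC)c1 | starting material
3 | lithium phenylacetylide | [Li]C#Cc1ccccc1 | intermediate (not isolated)
4 | lithium 1-(2,4,6-trimethoxyphenyl)-3-phenylprop-2-yn-1-olate (racemic) | [Li]OC(C#Cc1ccccc1)c1c(OC)cc(OC)cc1OC | intermediate (not isolated)
5 | 1-(2,4,6-trimethoxyphenyl)-3-phenylprop-2-yn-1-ol (racemic) | OC(C#Cc1ccccc1)c1c(OC)cc(OC)cc1OC | intermediate
6 | 1-(2,4,6-trimethoxyphenyl)-3-phenylprop-2-yn-1-one | COc1cc(OC)c(C(=O)C#Cc2ccccc2)c(OC)c1 | intermediate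
7 | 1-(3-bromo-2,4,6-trimethoxyphenyl)-3-phenylprop-2-yn-1-one | COc1cc(OC)c(C(=O)C#Cc2ccccc2)c(OC)c1Br | intermediate (not isolated)
8 | 1-(3,5-dibromo-2,4,6-trimethoxyphenyl)-3-phenylprop-2-yn-1-one | COc1c(Br)c(OC)c(C(=O)C#Cc2ccccc2)c(OC)c1Br | intermediate
9 | 6,8-dibromo-3-iodo-5,7-dimethoxy-1-methyl-4-oxo-2-phenyl-4H-chromen-1-ium chloride | C[O+]1C(=C(I)C(=O)c2c(OC)c(Br)c(OC)c(Br)c21)c1ccccc1.[Cl-] | intermediate (not isolated)
10 | 6,8-dibromo-3-iodo-5,7-dimethoxy-2-phenyl-4H-chromen-4-one | COc1c(Br)c(OC)c2c(=O)c(I)c(-c3ccccc3)oc2c1Br | intermediate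
11 | 6,8-dibromo-3,5,7-trimethoxy-2-phenyl-4H-chromen-4-one | COc1c(Br)c(OC)c2c(=O)c(OC)c(-c3ccccc3)oc2c1Br | intermediate (not isolated)
12 | 8-bromo-3,5,6,7-tetramethoxy-2-phenyl-4H-chromen-4-one | COc1c(OC)c(OC)c2c(=O)c(OC)c(-c3ccccc3)oc2c1Br | intermediate (not isolated)
13 | 6-bromo-3,5,7,8-tetramethoxy-2-phenyl-4H-chromen-4-one | COc1c(Br)c(OC)c2c(=O)c(OC)c(-c3ccccc3)oc2c1OC | intermediate (not isolated)
14 | 3,5,6,7,8-pentamethoxy-2-phenyl-4H-chromen-4-one (3,5,6,7,8-pentamethoxyflavone, achiral) | COc1c(OC)c(OC)c2c(=O)c(OC)c(-c3ccccc3)oc2c1OC | target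

**Counts and risks**

Total step count: 5. Longest linear sequence: 5 (1/2 → 5 → 6 → 8 → 10 → 14).

**Step 5 carries the most risk.**
- Failure modes: the C3–I bond may be reduced. Methoxide may open the pyranone, and the opened form could re-close under copper to an aurone-type product. Hydrodebromination may erode the yield over three couplings.
- Fallback: make the C3–O bond by oxidising a carbon–boron bond instead of by coupling. It sets out from 10 and comes back at 11.
- Selective iodine–magnesium exchange (iPrMgCl·LiCl, THF, −40 °C, electron-rich aryl bromides untouched) gives 3-(chloromagnesio)-6,8-dibromo-5,7-dimethoxyflavone F1.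
- B(OMe)3 traps it as dimethyl (6,8-dibromo-5,7-dimethoxy-4-oxo-2-phenyl-4H-chromen-3-yl)boronate F2.
- H2O2/NaHCO3 oxidises this to 6,8-dibromo-3-hydroxy-5,7-dimethoxyflavone F3, and MeI/K2CO3/acetone gives 11, now isolated.
- Compound 11 then needs only the two aryl bromide methoxylations, which are the well-known part of step 5, to reach 14.

**Step 4 is second.**
- Failure modes: ICl may simply add across the ynone to give a β-chloro-α-iodoenone. The buttressed ortho-OMe may also be too hindered to close the ring.
- Fallback: separate ring closure from iodination. It sets out from 8 and comes back at 10.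
- BCl3 (CH2Cl2, −78 → 0 °C) cleaves one of the two equivalent carbonyl-chelated ortho-methyl ethers to give 1-(3,5-dibromo-2-hydroxy-4,6-dimethoxyphenyl)-3-phenylprop-2-yn-1-one F4.
- K2CO3 in refluxing acetone closes it by 6-endo oxa-Michael addition to 6,8-dibromo-5,7-dimethoxyflavone F5.
- I2/CAN in MeCN at 65 °C iodinates the only reactive C–H (C3) to give 10.

**Step 3 is third.**
- Failure modes: attack of bromine on the alkyne, or ipso-bromodeacylation of the very electron-rich aryl ketone.
- Fallback: brominate before any alkyne is present. It sets out from 2 and comes back at 8.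
- NBS (2.1 equiv, MeCN) converts 2 into 3,5-dibromo-2,4,6-trimethoxybenzaldehyde F6.
- Acetylide 3 adds to give lithium 1-(3,5-dibromo-2,4,6-trimethoxyphenyl)-3-phenylprop-2-yn-1-olate F7.
- A water quench gives racemic 1-(3,5-dibromo-2,4,6-trimethoxyphenyl)-3-phenylprop-2-yn-1-ol F8, and MnO2 in CH2Cl2 oxidises this to 8.

**Further compounds**
F1 | step 5 | 3-(chloromagnesio)-6,8-dibromo-5,7-dimethoxyflavone | COc1c(Br)c(OC)c2c(=O)c([Mg]Cl)c(-c3ccccc3)oc2c1Br
F2 | step 5 | dimethyl (6,8-dibromo-5,7-dimethoxy-4-oxo-2-phenyl-4H-chromen-3-yl)boronate | COc1c(Br)c(OC)c2c(=O)c(B(OC)OC)c(-c3ccccc3)oc2c1Br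
F3 | step 5 | 6,8-dibromo-3-hydroxy-5,7-dimethoxyflavone | COc1c(Br)c(OC)c2c(=O)c(O)c(-c3ccccc3)oc2c1Br
F4 | step 4 | 1-(3,5-dibromo-2-hydroxy-4,6-dimethoxyphenyl)-3-phenylprop-2-yn-1-one | COc1c(Br)c(O)c(C(=O)C#Cc2ccccc2)c(OC)c1Br
F5 | step 4 | 6,8-dibromo-5,7-dimethoxyflavone | COc1c(Br)c(OC)c2c(=O)cc(-c3ccccc3)oc2c1Br
F6 | step 3 | 3,5-dibromo-2,4,6-trimethoxybenzaldehyde | COc1c(Br)c(OC)c(C=O)c(OC)c1Br
F7 | step 3 | lithium 1-(3,5-dibromo-2,4,6-trimethoxyphenyl)-3-phenylprop-2-yn-1-olate (racemic) | [Li]OC(C#Cc1ccccc1)c1c(OC)c(Br)c(OC)c(Br)c1OC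
F8 | step 3 | 1-(3,5-dibromo-2,4,6-trimethoxyphenyl)-3-phenylprop-2-yn-1-ol (racemic) | OC(C#Cc1ccccc1)c1c(OC)c(Br)c(OC)c(Br)c1OC
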